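**Retrosynthetic overview** (gibberellane numbering: ring A = C1–C5 and C10; C6 carries carboxyl C7; C8 and C13 are bridgeheads; C16=C17 is the methylene)
1. The route rests on one feature: C10 of ring A is para to the C3 oxygen and is bonded to the benzylic methine C9, which sits next to bridgehead C8. Ring B is therefore closed last, by anodic coupling of a C9=C11 silyl enol ether with the pendant anisole (C9–C10 bond).
2. The bicyclo[3.2.1]octane comes from 3,5-dimethoxybenzoic acid: Birch reductive alkylation creates C8 and ring C, a 2-lithioallyl closure onto C13 makes ring D, and a salt resolution fixes C8/C13.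
3. C6 and C7 are added by Arndt–Eistert homologation and palladium-catalysed enolate arylation with 3-bromo-2-methylanisole. C6 is left as both epimers until ring B exists, then set by equilibration.
4. After ring B: C11 deoxygenation, phenol release, ortho-formylation at C2, diazoacetate annulation of the furan ester, desilylation, saponification.
5. Ring order: C, D, B, furan (ring A arrives intact).

Key step: step 9

Remark: in step 4 the 1-phenylethylamine is defined as the enantiomer whose salt with the (1S,5R) acid is the less soluble one.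

**Step 1**
Reactants: 1 3,5-dimethoxybenzoic acid; 2 2,3-dibromopropene
Product: 3 1-(2-bromoprop-2-en-1-yl)-3,5-dimethoxycyclohexa-2,5-diene-1-carboxylic acid
Conditions: Li (3 equiv), NH3(l)/THF, −78 °C; isoprene; then 2, −78 to −33 °C; NH4Cl, cold NaH2PO4 (aq) to pH 5
Reagents that add atoms: none
Why: Birch reductive alkylation: the benzoate is reduced to the carboxylate-stabilised dienolate (C8 and C12 become sp3), which is alkylated at C8 by the allylic bromide of 2 once excess metal is destroyed, leaving the vinyl bromide and both enol ethers intact; no stereocentre is formed.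

**Step 2**
Reactants: 3
Product: 4 racemic 1-(2-bromoprop-2-en-1-yl)-3-methoxy-5-oxocyclohex-3-ene-1-carboxylic acid
Conditions: 1 M HCl, THF, 0 °C to rt (short contact)
Reagents that add atoms: water, O
Why: Enol ether hydrolysis followed by conjugation stops at the vinylogous ester, because a 3-methoxyenone hydrolyses far more slowly than an isolated enol ether; this differentiates the two ring arms and makes C8 a stereocentre, formed as the racemate.

**Step 3**
Reactants: 4
Product: 7 racemic 5-(tert-butyldimethylsilyloxy)-6-methylidene-3-oxobicyclo[3.2.1]octane-1-carboxylic acid, via bicyclic dilithium alkoxide carboxylate 5 (not isolated), via silyl ester silyl ether 6 (not isolated)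
Conditions: t-BuLi (3.1 equiv), THF, −78 °C; TBSOTf (2.5 equiv), −78 to 0 °C; 1 M HCl, THF, rt
Reagents that add atoms: tert-butyldimethylsilyl triflate, CC(C)(C)[Si](C)(C)OS(=O)(=O)C(F)(F)F; water, O
Why: Bromine–lithium exchange gives the 2-lithioallyl group, which adds 1,2 to the vinylogous-ester carbonyl (5-exo closure of ring D, a Stork–Danheiser-type addition whose usual elimination is blocked by Bredt's rule); silylation of the bridgehead alkoxide forestalls retro-aldol cleavage, the acid work-up unmasks the C11 ketone, and C13 is set relative to C8 by the ring geometry.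

**Step 4**
Reactants: 7
Product: 8 (1S,5R)-5-(tert-butyldimethylsilyloxy)-6-methylidene-3-oxobicyclo[3.2.1]octane-1-carboxylic acid
Conditions: the enantiomer of 1-phenylethylamine (1 equiv) that delivers (1S,5R)-8, EtOAc, recrystallisation of the salt; 1 M HCl, EtOAc
Reagents that add atoms: none
Why: Classical resolution of a carboxylic acid through diastereomeric ammonium salts; this step fixes the absolute configuration of C8 and C13.

**Step 5**
Reactants: 8
Product: 10 2-diazo-1-[5-(tert-butyldimethylsilyloxy)-6-methylidene-3-oxobicyclo[3.2.1]oct-1-yl]ethan-1-one (bridgeheads as in 8), via acid chloride 9 (not isolated)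
Conditions: (COCl)2, DMF (cat.), CH2Cl2, 0 °C to rt, evaporate; CH2N2 (3 equiv), Et2O, 0 °C
Reagents that add atoms: diazomethane, C=[N+]=[N-]; oxalyl chloride, O=C(Cl)C(=O)Cl (chlorine of 9 only)
Why: First stage of the Arndt–Eistert homologation: the bridgehead acid chloride acylates diazomethane and a second equivalent takes up the HCl, while the ketone and the silyl ether are inert.

**Step 6**
Reactants: 10
Product: 11 methyl 2-[5-(tert-butyldimethylsilyloxy)-6-methylidene-3-oxobicyclo[3.2.1]oct-1-yl]acetate (bridgeheads as in 8)
Conditions: AgO2CPh (10 mol %), Et3N, MeOH, rt, dark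
Reagents that add atoms: methanol, CO
Why: Silver-catalysed Wolff rearrangement: bridgehead C8 migrates to the carbene carbon (the future C6) and methanol traps the ketene as the ester (the future C7).

**Step 7**
Reactants: 11
Product: 12 methyl 2-[3,5-bis(tert-butyldimethylsilyloxy)-6-methylidenebicyclo[3.2.1]oct-2-en-1-yl]acetate (C9=C11 enol ether)
Conditions: LiN(i-Pr)2 (1.05 equiv), THF, −78 °C; TBSOTf (1.1 equiv), −78 °C; NaHCO3 (aq)
Reagents that add atoms: tert-butyldimethylsilyl triflate, CC(C)(C)[Si](C)(C)OS(=O)(=O)C(F)(F)F
Why: Kinetic enolate formation and O-silylation: the axial C9 proton should be removed in preference to C12-H, which is deactivated by the beta-silyloxy group on C13 and screened by the bulky bridgehead silyl ether, and the ester alpha-protons are less acidic than those of the ketone.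

**Step 8**
Reactants: 12; 13 3-bromo-2-methylanisole (1-bromo-3-methoxy-2-methylbenzene)
Product: 14 methyl 2-[3,5-bis(tert-butyldimethylsilyloxy)-6-methylidenebicyclo[3.2.1]oct-2-en-1-yl]-2-(3-methoxy-2-methylphenyl)acetate (both C6 epimers)
Conditions: LiNCy2 (2.3 equiv), Pd(dba)2 (3 mol %), P(t-Bu)3 (3 mol %), toluene, rt; NH4Cl (aq)
Reagents that add atoms: none
Why: Buchwald–Hartwig-type alpha-arylation of an ester enolate: oxidative addition of 13 to zerovalent palladium, enolate transmetalation and reductive elimination form C6–C5, the silyl enol ether being inert without fluoride; C6 forms as both epimers, which converge in step 10.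

**Step 9**
Reactants: 14
Product: 15 tetracyclic 11-ketone ester, methyl 13-(tert-butyldimethylsilyloxy)-3-methoxy-11-oxoallogibberate skeleton with cis B/C fusion (both C6 epimers)
Conditions: constant-current electrolysis, undivided cell, reticulated vitreous carbon anode, Pt cathode, 0.1 M LiClO4 in MeCN/i-PrOH 4:1, 2,6-lutidine (4 equiv), 2.1 F/mol, rt
Reagents that add atoms: none
Why: Anodic one-electron oxidation of the silyl enol ether, the most easily oxidised group, gives a radical cation electrophilic at C9; the anisole carbon para to methoxy (C10) attacks it, and a second electron transfer, loss of the C10 proton to 2,6-lutidine and transfer of the silyl group to isopropanol leave the C11 ketone. The closest known reaction type is the anodic coupling of silyl enol ethers with tethered furans and electron-rich arenes under the same LiClO4/lutidine conditions. Ring B closes in the 5-exo mode with respect to the C9=C11 bond. The new stereocentre C9 is controlled by the bridgehead tether: C6 on C8 lies almost in the enol ether plane and is tilted toward the C14 face, so C10 can reach C9 only on the face turned away from the C15–C16 bridge, giving the cis B/C fusion with H9 syn to C15. The step needs chemoselective oxidation and a single arene position: controlled charge at constant current keeps the potential at the enol ether (the anisole is harder and the 1,1-disubstituted alkene much harder to oxidise), and only C10 is both within reach and activated, the other ortho position carrying the methyl group. Both C6 epimers should cyclise, since C6 is not part of the reacting array.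

**Step 10**
Reactants: 15
Product: 16 methyl 13-(tert-butyldimethylsilyloxy)-3-methoxy-11-oxoallogibberate (C6 ester cis to H9 and C15; H9 syn to C15)
Conditions: NaOMe (0.3 equiv), MeOH, rt; chromatography, the minor C6 epimer is resubmitted
Reagents that add atoms: none
Why: Base equilibration through the ester enolate (C6) and the ketone enolate (C9): ring B is an envelope with C8 as flap, so the ester cis to H9 is pseudo-axial and clear of the C4 methyl whereas its epimer would lie pseudo-equatorial against that peri methyl, and the cis B/C fusion is the only low-strain arrangement at C9.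

**Step 11**
Reactants: 16
Product: 17 C11 tosylhydrazone of 16
Conditions: TsNHNH2 (1.5 equiv), EtOH, 60 °C
Reagents that add atoms: 4-methylbenzenesulfonohydrazide, Cc1ccc(cc1)S(=O)(=O)NN
Why: Condensation of the C11 ketone with the sulfonyl hydrazide gives the tosylhydrazone, the first stage of a Caglioti-type deoxygenation; no stereocentre changes.

**Step 12**
Reactants: 17
Product: 18 methyl 13-(tert-butyldimethylsilyloxy)-3-methoxyallogibberate (C11 now CH2)
Conditions: catecholborane (3 equiv), CHCl3, 0 °C to rt; NaOAc·3H2O, reflux
Reagents that add atoms: none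
Why: Hydroboration of the C=N bond and acetate-induced loss of sulfinate and nitrogen from the resulting hydrazine give the methylene group (catecholborane variant of the Caglioti reduction) under mild, non-basic conditions that leave the ester, C6 and the 1,1-disubstituted alkene untouched.

**Step 13**
Reactants: 18
Product: 19 13-(tert-butyldimethylsilyloxy)-3-hydroxyallogibberic acid (phenol and free C7 acid)
Conditions: NaSEt (8 equiv), DMF, 120 °C; 1 M HCl, 0 °C
Reagents that add atoms: none
Why: SN2 dealkylation by thiolate cleaves the aryl methyl ether and also the methyl ester at their methyl carbons, avoiding the strong acids that would provoke Wagner–Meerwein rearrangement of the 16-ene/13-oxygen unit.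

**Step 14**
Reactants: 19
Product: 20 methyl 13-(tert-butyldimethylsilyloxy)-3-hydroxyallogibberate
Conditions: Me3SiCHN2, toluene/MeOH 4:1, 0 °C
Reagents that add atoms: (trimethylsilyl)diazomethane, C[Si](C)(C)C=[N+]=[N-]
Why: Diazoalkane O-methylation is selective for the carboxylic acid over the less acidic phenol and restores the ester that must mask C7 during the diazoacetate step.

**Step 15**
Reactants: 20
Product: 21 methyl 13-(tert-butyldimethylsilyloxy)-2-formyl-3-hydroxyallogibberate
Conditions: MgCl2 (2 equiv), Et3N (4 equiv), (CH2O)n (6 equiv), MeCN, reflux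
Reagents that add atoms: paraformaldehyde (formaldehyde), C=O
Why: Magnesium-phenoxide-directed ortho-formylation (Casnati–Skattebøl type) can only take place at C2, the single free ortho position, since C4 carries the methyl group.

**Step 16**
Reactants: 21
Product: 23 13-O-tert-butyldimethylsilyl pharbinilic acid furan ethyl ester C7 methyl ester, via dihydrobenzofuranol hemiacetal 22 (not isolated)
Conditions: N2CHCO2Et (1.5 equiv), HBF4·OEt2 (10 mol %), CH2Cl2, rt; then TsOH·H2O (0.2 equiv), 35 °C
Reagents that add atoms: ethyl diazoacetate, CCOC(=O)C=[N+]=[N-]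
Why: Acid-catalysed addition of the diazoacetate to the aldehyde, 1,2-aryl shift with loss of nitrogen and hemiacetal formation with the phenol give 22, whose dehydration aromatises the furan with the ester on the carbon bonded to C2 (benzofuran-3-carboxylate synthesis from a salicylaldehyde).

**Step 17**
Reactants: 23
Product: 24 pharbinilic acid furan ethyl ester C7 methyl ester (free C13 hydroxyl)
Conditions: Bu4NF (3 equiv), THF, 50 °C
Reagents that add atoms: none
Why: Fluoride-induced desilylation cleaves the hindered bridgehead silyl ether through Si–F bond formation without touching the esters or the alkene.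

**Step 18**
Reactants: 24
Product: 25 pharbinilic acid
Conditions: LiOH (10 equiv), THF/MeOH/H2O, 55 °C; 1 M HCl to pH 3, 0 °C
Reagents that add atoms: lithium hydroxide, [Li+].[OH-]
Why: Saponification (BAc2) of the furan ethyl ester and of the hindered C7 methyl ester followed by cold, brief acidification gives the diacid; C6 already holds the configuration favoured at equilibrium, so the basic conditions should not erode it.

**Compound list**
1 | 3,5-dimethoxybenzoic acid | COc1cc(OC)cc(C(=O)O)c1 | starting material
2 | 2,3-dibromopropene | C=C(Br)CBr | starting material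
3 | 1-(2-bromoprop-2-en-1-yl)-3,5-dimethoxycyclohexa-2,5-diene-1-carboxylic acid (achiral) | C=C(Br)CC1(C(=O)O)C=C(OC)CC(OC)=C1 | intermediate
4 | racemic 1-(2-bromoprop-2-en-1-yl)-3-methoxy-5-oxocyclohex-3-ene-1-carboxylic acid | C=C(Br)CC1(C(=O)O)CC(=O)C=C(OC)C1 | intermediate
5 | racemic dilithium 3-methoxy-6-methylidene-5-oxidobicyclo[3.2.1]oct-3-ene-1-carboxylate | C=C1CC2(CC1([O-])C=C(OC)C2)C(=O)[O-].[Li+].[Li+] | intermediate
6 | racemic tert-butyldimethylsilyl 5-(tert-butyldimethylsilyloxy)-3-methoxy-6-methylidenebicyclo[3.2.1]oct-3-ene-1-carboxylate | C=C1CC2(CC1(O[Si](C)(C)C(C)(C)C)C=C(OC)C2)C(=O)O[Si](C)(C)C(C)(C)C | intermediate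
7 | racemic 5-(tert-butyldimethylsilyloxy)-6-methylidene-3-oxobicyclo[3.2.1]octane-1-carboxylic acid | C=C1CC2(CC1(O[Si](C)(C)C(C)(C)C)CC(=O)C2)C(=O)O | intermediate
8 | (1S,5R)-5-(tert-butyldimethylsilyloxy)-6-methylidene-3-oxobicyclo[3.2.1]octane-1-carboxylic acid | C=C1C[C@@]2(C[C@@]1(O[Si](C)(C)C(C)(C)C)CC(=O)C2)C(=O)O | intermediate
9 | acid chloride of 8 | C=C1C[C@@]2(C[C@@]1(O[Si](C)(C)C(C)(C)C)CC(=O)C2)C(=O)Cl | intermediate
10 | bridgehead diazomethyl ketone derived from 8 | C=C1C[C@@]2(C[C@@]1(O[Si](C)(C)C(C)(C)C)CC(=O)C2)C(=O)C=[N+]=[N-] | intermediate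
11 | methyl 2-[5-(tert-butyldimethylsilyloxy)-6-methylidene-3-oxobicyclo[3.2.1]oct-1-yl]acetate, bridgeheads as in 8 | C=C1C[C@@]2(C[C@@]1(O[Si](C)(C)C(C)(C)C)CC(=O)C2)CC(=O)OC | intermediate
12 | methyl 2-[3,5-bis(tert-butyldimethylsilyloxy)-6-methylidenebicyclo[3.2.1]oct-2-en-1-yl]acetate, bridgeheads as in 8 | C=C1C[C@@]2(C[C@@]1(O[Si](C)(C)C(C)(C)C)CC(O[Si](C)(C)C(C)(C)C)=C2)CC(=O)OC | intermediate
13 | 3-bromo-2-methylanisole | COc1cccc(Br)c1C | starting material
14 | methyl 2-[3,5-bis(tert-butyldimethylsilyloxy)-6-methylidenebicyclo[3.2.1]oct-2-en-1-yl]-2-(3-methoxy-2-methylphenyl)acetate, both C6 epimers (C6 left open in the SMILES) | C=C1C[C@@]2(C[C@@]1(O[Si](C)(C)C(C)(C)C)CC(O[Si](C)(C)C(C)(C)C)=C2)C(C(=O)OC)c1cccc(OC)c1C | intermediate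
15 | tetracyclic 11-ketone methyl ester, cis B/C fusion, both C6 epimers (C6 left open in the SMILES) | C=C1C[C@]23C[C@@]1(O[Si](C)(C)C(C)(C)C)CC(=O)[C@H]2c1ccc(OC)c(C)c1C3C(=O)OC | intermediate
16 | methyl 13-(tert-butyldimethylsilyloxy)-3-methoxy-11-oxoallogibberate (C6 ester cis to H9) | C=C1C[C@]23C[C@@]1(O[Si](C)(C)C(C)(C)C)CC(=O)[C@H]2c1ccc(OC)c(C)c1[C@@H]3C(=O)OC | intermediate
17 | C11 tosylhydrazone of 16 | C=C1C[C@]23C[C@@]1(O[Si](C)(C)C(C)(C)C)CC(=NNS(=O)(=O)c4ccc(C)cc4)[C@H]2c1ccc(OC)c(C)c1[C@@H]3C(=O)OC | intermediate
18 | methyl 13-(tert-butyldimethylsilyloxy)-3-methoxyallogibberate | C=C1C[C@]23C[C@@]1(O[Si](C)(C)C(C)(C)C)CC[C@H]2c1ccc(OC)c(C)c1[C@@H]3C(=O)OC | intermediate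
19 | 13-(tert-butyldimethylsilyloxy)-3-hydroxyallogibberic acid | C=C1C[C@]23C[C@@]1(O[Si](C)(C)C(C)(C)C)CC[C@H]2c1ccc(O)c(C)c1[C@@H]3C(=O)O | intermediate
20 | methyl 13-(tert-butyldimethylsilyloxy)-3-hydroxyallogibberate | C=C1C[C@]23C[C@@]1(O[Si](C)(C)C(C)(C)C)CC[C@H]2c1ccc(O)c(C)c1[C@@H]3C(=O)OC | intermediate
21 | methyl 13-(tert-butyldimethylsilyloxy)-2-formyl-3-hydroxyallogibberate | C=C1C[C@]23C[C@@]1(O[Si](C)(C)C(C)(C)C)CC[C@H]2c1cc(C=O)c(O)c(C)c1[C@@H]3C(=O)OC | intermediate
22 | 2-hydroxy-2,3-dihydrobenzofuran-3-carboxylate hemiacetal (mixture at the two new centres) | C=C1C[C@]23C[C@@]1(O[Si](C)(C)C(C)(C)C)CC[C@H]2c1cc2C(C(=O)OCC)C(O)Oc2c(C)c1[C@@H]3C(=O)OC | intermediate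
23 | 13-O-tert-butyldimethylsilyl pharbinilic acid furan ethyl ester C7 methyl ester | C=C1C[C@]23C[C@@]1(O[Si](C)(C)C(C)(C)C)CC[C@H]2c1cc2c(C(=O)OCC)coc2c(C)c1[C@@H]3C(=O)OC | intermediate
24 | pharbinilic acid furan ethyl ester C7 methyl ester | C=C1C[C@]23C[C@@]1(O)CC[C@H]2c1cc2c(C(=O)OCC)coc2c(C)c1[C@@H]3C(=O)OC | intermediate
25 | pharbinilic acid | C=C1C[C@]23C[C@@]1(O)CC[C@H]2c1cc2c(C(=O)O)coc2c(C)c1[C@@H]3C(=O)O | target

**Step count and risks**
Total: 18 steps. Longest linear sequence: 18 steps (from 1; 13 enters at step 8).

Step 9 (anodic ring B closure). The radical cation may lose its silyl group or be trapped by solvent before the hindered arene attacks, or the more electron-rich product may be over-oxidised at the anode. The fallback is a two-electron palladium enolate arylation. It sets out from 14: buffered aqueous acetic acid in THF cleaves only the enol ether to give the keto arylacetate F1; NBS in MeCN brominates the anisole para to methoxy, at C10, to give the aryl bromide F2; Pd2(dba)3, P(t-Bu)3 and NaOt-Bu in toluene at 80 °C then effect intramolecular ketone alpha-arylation. Only the C9 enolate can reach C10, so no regiodefined enol ether is needed. The route is rejoined at 15.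

Step 7 (regioselective enol silane). Deprotonation may partly take place at C12, giving the C11=C12 enol ether that cannot cyclise. The fallback uses alkoxide direction in place of steric screening. It sets out from 11: HF·pyridine in THF removes the bridgehead silyl group to give the hydroxy keto ester F3; LiN(i-Pr)2 (2.2 equiv) at −78 °C forms the C13 alkoxide first, whose charge disfavours enolisation at the adjacent C12; TBSOTf (2.3 equiv) then silylates both oxygens. The route is rejoined at 12.

Step 8 (ester enolate arylation). Transmetalation and reductive elimination may be slow at the neopentyl-type enolate with an ortho-substituted aryl group, so that enolate decomposition or aryl halide reduction takes over. The fallback builds the arylacetate by Wolff rearrangement of an alpha-aryl diazoketone. It sets out from 8 by way of acid chloride 9: Negishi acylation with (3-methoxy-2-methylbenzyl)zinc chloride F4 (from the benzyl chloride and Zn) under Pd(PPh3)4 gives the benzyl ketone F5; diazo transfer with 4-acetamidobenzenesulfonyl azide and DBU, selective for the doubly activated methylene, gives the aryl diazoketone F6; AgO2CPh/Et3N in MeOH (or irradiation) makes C8 migrate and gives the keto arylacetate F1. Kinetic silylation of F1 (LiN(i-Pr)2 2.2 equiv, TBSOTf; any ketene acetal reverts on aqueous work-up) rejoins the route at 14.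

**Further compounds**
F1 | step 9 | methyl 2-[5-(tert-butyldimethylsilyloxy)-6-methylidene-3-oxobicyclo[3.2.1]oct-1-yl]-2-(3-methoxy-2-methylphenyl)acetate, both C6 epimers | C=C1C[C@@]2(C[C@@]1(O[Si](C)(C)C(C)(C)C)CC(=O)C2)C(C(=O)OC)c1cccc(OC)c1C
F2 | step 9 | methyl 2-(6-bromo-3-methoxy-2-methylphenyl)-2-[5-(tert-butyldimethylsilyloxy)-6-methylidene-3-oxobicyclo[3.2.1]oct-1-yl]acetate, both C6 epimers | C=C1C[C@@]2(C[C@@]1(O[Si](C)(C)C(C)(C)C)CC(=O)C2)C(C(=O)OC)c1c(Br)ccc(OC)c1C
F3 | step 7 | methyl 2-[5-hydroxy-6-methylidene-3-oxobicyclo[3.2.1]oct-1-yl]acetate, bridgeheads as in 8 | C=C1C[C@@]2(C[C@@]1(O)CC(=O)C2)CC(=O)OC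
F4 | step 8 | (3-methoxy-2-methylbenzyl)zinc chloride | COc1cccc(C[Zn]Cl)c1C
F5 | step 8 | 1-[5-(tert-butyldimethylsilyloxy)-6-methylidene-3-oxobicyclo[3.2.1]oct-1-yl]-2-(3-methoxy-2-methylphenyl)ethan-1-one | C=C1C[C@@]2(C[C@@]1(O[Si](C)(C)C(C)(C)C)CC(=O)C2)C(=O)Cc1cccc(OC)c1C
F6 | step 8 | 2-diazo-1-[5-(tert-butyldimethylsilyloxy)-6-methylidene-3-oxobicyclo[3.2.1]oct-1-yl]-2-(3-methoxy-2-methylphenyl)ethan-1-one | C=C1C[C@@]2(C[C@@]1(O[Si](C)(C)C(C)(C)C)CC(=O)C2)C(=O)C(=[N+]=[N-])c1cccc(OC)c1C
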